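All constants are those of an exercise; the run is a simulation.

The ratio [target]/[substrate] at which the addition stands still, with dissolved gas frozen at saturation, is the rest ratio 1.40, the equilibrium constant times the saturation concentration.

    gas phase ⇌ dissolved gas, rate k1*(csat - [dissolved gas]) (k1 = 7.54 min⁻¹, csat = 200 mM)
    substrate + dissolved gas ⇌ target (K2 = 7.0 M⁻¹, k2 = 2.17 M⁻¹ min⁻¹)
    dissolved gas + target → over-reacted product (k3 = 0.127 M⁻¹ min⁻¹)
    crystals ⇌ target, rate k4*(cs4 - [target]) while solid is left; crystals form when [target] > cs4 (cs4 = 0.067 M, k4 = 0.633 min⁻¹)
    2 dissolved gas → homo dimer (k5 = 0.137 M⁻¹ min⁻¹)

substrate 0.53 M; gas phase 200 mM (held); time 12 min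

- amounts and yields of target count crystals too
- two of one species on the left: rate k times its square, two consumed each time
- given per volume of solution although it is solid: crystals
- at the start none of the gas is dissolved
- run time (flask): 12 min

* how much target and crystals together there is at 12 min, in percent of the substrate charged
* concentration of dissolved gas in solution at 3.0 min, in percent of saturation
* the change that raises the amount of target and crystals together at 12 min, in percent of the substrate charged most ("none" if none brings more than 2 percentage points) (eta / beta / alpha / epsilon / none)
* amount of target and crystals together at 12 min, in percent of the substrate charged, after alpha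

- eta: doubling the saturation concentration of gas phase, all else as stated
- beta: doubling the dissolution coefficient of step 4, all else as stated
- alpha: doubling the transfer coefficient of step 1, all else as stated
- epsilon: doubling the solubility in step 4, all else as stated

For the next hand at the bench: the flask holds substrate, with gas entering faster than the charged substrate takes it up, 7.54 min⁻¹ against 1.15 min⁻¹. So dissolved gas can be frozen, though this reckoning stops short of the reading at 3.0 min:

[dissolved gas]/saturation with the whole charge present = 86.8%

The forward step then treats substrate as pseudo-first-order, with constant 0.434 min⁻¹ and, the way back not counted, half-life 1.60 min, short against 12 min. If crystals held dissolved target at its solubility, the reckoning would run: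

substrate at rest = 0.067 M / 1.40 = 0.0479 M, or 9.03% of the charge

over-reacted product = 3.85% of the charge

target and crystals = 87.1%

In this reckoning more dissolved target lowers that sum, since it leaves more substrate and feeds more over-reaction. Leave the solubility alone, since doubling it doubles the substrate at rest. Doubling the saturation gains 4.5 percentage points on the substrate at rest and costs 3.9 points in over-reaction. Faster transfer leaves the rest ratio as it is. Doubling the dissolution coefficient is this reckoning's pick.

The forecast gives 80.5%, below this reckoning's 87.1%, then 95.5%, beta and 81%, the choice resting on “keeping dissolved target low”.

The flask gives 81.0%, 95.6%, beta with a gain of 3.1 points, and 81.2%. The homo dimer reaches 0.0604 M at 12.0 min, yet its step makes no difference to the amount of target and crystals. The flask charged with 0.13 M of substrate holds 0% crystals at 12.0 min, and its target over substrate reads 1.35 against the rest ratio of 1.40.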